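**Strategy.** Everything rests on cutting the 2,2-dimethyl-2H-pyran (ring C) out of the finished dimer at two bonds: C5–CH= on aromatic ring A and O6–C(CH3)2. In one operation, an amine-salt-mediated Knoevenagel condensation of 3-methylbut-2-enal at C5, the only unsubstituted carbon of ring A, and an oxa-6π electrocyclisation onto O6, the hydroxyl ortho to the hexanoyl-bearing C1, make both bonds. The precursor is the complete CH2-bridged dimer: hexanoylphloroglucinol ring A carrying its para oxygen O4 as a tert-butyldimethylsilyl ether, joined at C3 to the (R)-configured acetyl geranyl methyl trione (ring B). The feature exploited is the lone C5–H flanked by blocked O4 and free O6.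

Key step: step 9

Assumption: pig liver esterase is taken to hydrolyse the pro-S ester group of diester 7, as expected for a 2-methylmalonate whose second substituent is a long lipophilic chain; the fallback to step 4 covers the opposite sense.

Numbering used: ring A is the aromatic ring (C1 hexanoyl, O2, C3 bridge, O4 para oxygen, C5, O6); ring B is the trione-derived ring; ring C is the pyran. CIP descriptors of ring B refer to the tautomer drawn; the spatial arrangement at the quaternary carbon is the same from 8 to 21.

**Route**

Step 1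
Reactants: 1 phloroglucinol; 2 hexanoyl chloride
Product: 3 1-(2,4,6-trihydroxyphenyl)hexan-1-one
Conditions: AlCl3 (3.5 equiv), CH2Cl2–MeNO2, 0 °C → 40 °C; then ice/2 M HCl
Reagents that add atoms: none
Why: Friedel–Crafts C-acylation of the electron-rich triol should stop after one acyl group because the chelated aryl ketone–AlCl3 complex deactivates the ring.

Step 2
Reactants: 3 1-(2,4,6-trihydroxyphenyl)hexan-1-one
Product: 4 1-[4-(tert-butyldimethylsilyloxy)-2,6-dihydroxyphenyl]hexan-1-one
Conditions: tBuMe2SiCl (1.05 equiv), imidazole (2.2 equiv), CH2Cl2–DMF (10:1), 0 °C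
Reagents that add atoms: tert-butyldimethylsilyl chloride, CC(C)(C)[Si](C)(C)Cl
Why: O-silylation should take the para hydroxyl selectively, since it is the most acidic and least hindered one while both ortho hydroxyls flank the ketone and are engaged in hydrogen bonding to it, and the product keeps two equivalent free ring carbons.

Step 3
Reactants: 5 dimethyl methylmalonate; 6 geranyl bromide
Product: 7 dimethyl 2-[(2E)-3,7-dimethylocta-2,6-dien-1-yl]-2-methylpropanedioate
Conditions: NaH (1.1 equiv), THF, 0 °C; then 6 (1.05 equiv), 0 °C → rt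
Reagents that add atoms: none
Why: SN2 alkylation of the malonate anion at the primary allylic bromide should keep the E alkene and give the prochiral quaternary carbon.

Step 4
Reactants: 7 dimethyl 2-[(2E)-3,7-dimethylocta-2,6-dien-1-yl]-2-methylpropanedioate
Product: 8 (2R)-2-[(2E)-3,7-dimethylocta-2,6-dien-1-yl]-3-methoxy-2-methyl-3-oxopropanoic acid
Conditions: pig liver esterase, 0.1 M phosphate buffer pH 7.5–DMSO (9:1), 30 °C, pH-stat with 1 M NaOH; then HCl to pH 2
Reagents that add atoms: water, O
Why: Enzymatic desymmetrisation (enantiotopic-group-selective ester hydrolysis) should cleave only the pro-S ester, so the chiral active site sets the quaternary centre as R, and the anionic half-ester is not hydrolysed further.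

Step 5
Reactants: 8 (2R)-half-ester; 9 pentane-2,4-dione
Product: 12 methyl (2R)-2-[(2E)-3,7-dimethylocta-2,6-dien-1-yl]-2-methyl-3,5,7-trioxooctanoate, via acyl imidazolide 10 (not isolated), via pentane-2,4-dione dilithium dianion 11 (not isolated)
Conditions: 8, 1,1'-carbonyldiimidazole (1.1 equiv), THF, rt; added to 11 [9 (3.5 equiv), LiN(iPr)2 (7 equiv), THF, −78 → 0 °C] at −78 → −20 °C; 1 M HCl
Reagents that add atoms: none
Why: Claisen-type C-acylation of a 1,3-diketone dianion at its terminal carbanion by the acyl imidazolide should be chemoselective, because the imidazolide is far more electrophilic than the hindered methyl ester on the same non-enolisable carbon, so the two carboxyl carbons stay distinct and the stereocentre is carried through unchanged.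

Step 6
Reactants: 12 methyl (2R)-2-geranyl-2-methyl-3,5,7-trioxooctanoate
Product: 13 (4R)-2-acetyl-4-[(2E)-3,7-dimethylocta-2,6-dien-1-yl]-3,5-dihydroxy-4-methylcyclohexa-2,5-dien-1-one (enol form of the acetyl geranyl methyl trione)
Conditions: KOtBu (3 equiv), THF, 0 → 50 °C; then 1 M HCl
Reagents that add atoms: none
Why: Intramolecular Claisen (Dieckmann-type) condensation of the doubly stabilised C6 carbanion onto the ester is the only six-membered C–C closure open to the chain and should be driven by irreversible deprotonation of the acidic trione, with the quaternary centre untouched because it cannot enolise.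

Step 7
Reactants: 13 acetyl geranyl methyl trione; 14 N,N-dimethylmethyleneiminium iodide
Product: 15 (4R)-2-acetyl-6-[(dimethylammonio)methyl]-4-[(2E)-3,7-dimethylocta-2,6-dien-1-yl]-3,5-dihydroxy-4-methylcyclohexa-2,5-dien-1-one iodide (Mannich salt)
Conditions: 14 (1.05 equiv), MeCN, 0 °C → rt, no added base; evaporate
Reagents that add atoms: none
Why: Mannich aminomethylation should occur at C6, the only unsubstituted nucleophilic carbon of the enolised trione, and running it without base keeps the product as its ammonium salt so that it cannot eliminate and dimerise.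

Step 8
Reactants: 15 Mannich salt; 4 1-[4-(tert-butyldimethylsilyloxy)-2,6-dihydroxyphenyl]hexan-1-one
Product: 17 1-[4-(tert-butyldimethylsilyloxy)-3-{[(3R)-5-acetyl-3-[(2E)-3,7-dimethylocta-2,6-dien-1-yl]-2,4-dihydroxy-3-methyl-6-oxocyclohexa-1,4-dien-1-yl]methyl}-2,6-dihydroxyphenyl]hexan-1-one, via methylidene trione 16 (not isolated)
Conditions: 4 (2.5 equiv), NaOAc (1.5 equiv), MeCN, 60 °C
Reagents that add atoms: none
Why: Buffered loss of dimethylamine from the Mannich salt should unmask the methylidene trione, a strong conjugate acceptor, which is attacked in a Friedel–Crafts-type Michael addition by C3 of the arene (equivalent to C5 by symmetry, so no regioisomer is possible), excess arene limiting a second alkylation.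

Step 9
Reactants: 17 silylated bridged dimer; 18 3-methylbut-2-enal
Product: 20 1-[5-(tert-butyldimethylsilyloxy)-6-{[(3R)-5-acetyl-3-[(2E)-3,7-dimethylocta-2,6-dien-1-yl]-2,4-dihydroxy-3-methyl-6-oxocyclohexa-1,4-dien-1-yl]methyl}-7-hydroxy-2,2-dimethyl-2H-chromen-8-yl]hexan-1-one, via ring-A dienone 19 (not isolated)
Conditions: ethylenediammonium diacetate (0.3 equiv), 18 (3 equiv), toluene, 80 °C
Reagents that add atoms: none
Why: The diammonium diacetate turns the enal into an iminium ion, which is attacked by C5 of ring A, the only unsubstituted carbon in the molecule that is activated by a free ortho hydroxyl (Knoevenagel-type condensation), and loss of the amine gives the ring-A 1-oxatriene 19, in which O6 has become the carbonyl oxygen. Thermal disrotatory oxa-6π electrocyclisation of 19 then joins O6 to the C(CH3)2 terminus, closing the six-membered pyran (ring C) in a pericyclic mode, formally 6-endo at the alkene, and restoring the aromaticity of ring A. The closest known reaction type is the amine-salt-mediated formal [3+3] annulation of phenols and 1,3-dicarbonyl compounds with α,β-unsaturated aldehydes to 2H-chromenes and 2H-pyrans. No stereocentre is created, since the new sp3 carbon carries two methyl groups, and the quaternary centre of ring B is remote and non-enolisable. The step needs site selectivity (C5 only) and regioselective closure (O6, not O4): the first is secured because every carbon of ring B and C1 and C3 of ring A are fully substituted, the second because O4 is a silyl ether and cannot become the dienone carbonyl, while O6 is the only free oxygen ortho to C5.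

Step 10
Reactants: 20 silylated chromene dimer
Product: 21 1-[6-{[(3R)-5-acetyl-3-[(2E)-3,7-dimethylocta-2,6-dien-1-yl]-2,4-dihydroxy-3-methyl-6-oxocyclohexa-1,4-dien-1-yl]methyl}-5,7-dihydroxy-2,2-dimethyl-2H-chromen-8-yl]hexan-1-one (CNP0319887.1)
Conditions: Bu4NF (1.5 equiv), AcOH (1.5 equiv), THF, 0 °C
Reagents that add atoms: none
Why: Fluoride-induced cleavage of the aryl silyl ether should be fast at 0 °C, and the acetic acid buffer keeps the methylene bridge, the chromene and the enolised trione away from strongly basic fluoride or phenoxide.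

**Compound list**

1 | phloroglucinol | Oc1cc(O)cc(O)c1 | starting material
2 | hexanoyl chloride | CCCCCC(Cl)=O | starting material
3 | 1-(2,4,6-trihydroxyphenyl)hexan-1-one | CCCCCC(=O)c1c(O)cc(O)cc1O | intermediate
4 | 1-[4-(tert-butyldimethylsilyloxy)-2,6-dihydroxyphenyl]hexan-1-one | CCCCCC(=O)c1c(O)cc(O[Si](C)(C)C(C)(C)C)cc1O | intermediate
5 | dimethyl methylmalonate | COC(=O)C(C)C(=O)OC | starting material
6 | geranyl bromide, (2E)-1-bromo-3,7-dimethylocta-2,6-diene | BrC/C=C(\C)CCC=C(C)C | starting material
7 | dimethyl 2-[(2E)-3,7-dimethylocta-2,6-dien-1-yl]-2-methylpropanedioate | COC(=O)C(C)(C/C=C(\C)CCC=C(C)C)C(=O)OC | intermediate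
8 | (2R)-2-[(2E)-3,7-dimethylocta-2,6-dien-1-yl]-3-methoxy-2-methyl-3-oxopropanoic acid | COC(=O)[C@](C)(C/C=C(\C)CCC=C(C)C)C(O)=O | intermediate
9 | pentane-2,4-dione | CC(=O)CC(C)=O | starting material
10 | methyl (2R)-2-[(2E)-3,7-dimethylocta-2,6-dien-1-yl]-3-(1H-imidazol-1-yl)-2-methyl-3-oxopropanoate (acyl imidazolide, not isolated) | COC(=O)[C@](C)(C/C=C(\C)CCC=C(C)C)C(=O)n1ccnc1 | intermediate
11 | dilithium salt of the pentane-2,4-dione 1,3-dianion (not isolated) | [Li+].[Li+].C=C([O-])C=C(C)[O-] | intermediate
12 | methyl (2R)-2-[(2E)-3,7-dimethylocta-2,6-dien-1-yl]-2-methyl-3,5,7-trioxooctanoate | COC(=O)[C@](C)(C/C=C(\C)CCC=C(C)C)C(=O)CC(=O)CC(C)=O | intermediate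
13 | (4R)-2-acetyl-4-[(2E)-3,7-dimethylocta-2,6-dien-1-yl]-3,5-dihydroxy-4-methylcyclohexa-2,5-dien-1-one | CC(=O)C1=C(O)[C@](C)(C/C=C(\C)CCC=C(C)C)C(O)=CC1=O | intermediate
14 | N,N-dimethylmethyleneiminium iodide | C[N+](C)=C.[I-] | starting material
15 | (4R)-2-acetyl-6-[(dimethylammonio)methyl]-4-[(2E)-3,7-dimethylocta-2,6-dien-1-yl]-3,5-dihydroxy-4-methylcyclohexa-2,5-dien-1-one iodide | CC(=O)C1=C(O)[C@](C)(C/C=C(\C)CCC=C(C)C)C(O)=C(C[NH+](C)C)C1=O.[I-] | intermediate
16 | 2-acetyl-4-[(2E)-3,7-dimethylocta-2,6-dien-1-yl]-3-hydroxy-4-methyl-6-methylidenecyclohex-2-ene-1,5-dione (4S by the sequence rule, spatial arrangement unchanged; not isolated) | CC(=O)C1=C(O)[C@](C)(C/C=C(\C)CCC=C(C)C)C(=O)C(=C)C1=O | intermediate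
17 | 1-[4-(tert-butyldimethylsilyloxy)-3-{[(3R)-5-acetyl-3-[(2E)-3,7-dimethylocta-2,6-dien-1-yl]-2,4-dihydroxy-3-methyl-6-oxocyclohexa-1,4-dien-1-yl]methyl}-2,6-dihydroxyphenyl]hexan-1-one | CCCCCC(=O)c1c(O)c(CC2=C(O)[C@@](C)(C/C=C(\C)CCC=C(C)C)C(O)=C(C(C)=O)C2=O)c(O[Si](C)(C)C(C)(C)C)cc1O | intermediate
18 | 3-methylbut-2-enal | CC(C)=CC=O | starting material
19 | ring-A 1-oxatriene: 17 with C5 carrying an exocyclic =CH–CH=C(CH3)2 unit and O6 as ring carbonyl (not isolated; exocyclic alkene geometry not fixed) | CCCCCC(=O)C1=C(O)C(CC2=C(O)[C@@](C)(C/C=C(\C)CCC=C(C)C)C(O)=C(C(C)=O)C2=O)=C(O[Si](C)(C)C(C)(C)C)C(=CC=C(C)C)C1=O | intermediate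
20 | 1-[5-(tert-butyldimethylsilyloxy)-6-{[(3R)-5-acetyl-3-[(2E)-3,7-dimethylocta-2,6-dien-1-yl]-2,4-dihydroxy-3-methyl-6-oxocyclohexa-1,4-dien-1-yl]methyl}-7-hydroxy-2,2-dimethyl-2H-chromen-8-yl]hexan-1-one | CCCCCC(=O)c1c(O)c(CC2=C(O)[C@@](C)(C/C=C(\C)CCC=C(C)C)C(O)=C(C(C)=O)C2=O)c(O[Si](C)(C)C(C)(C)C)c2c1OC(C)(C)C=C2 | intermediate
21 | 1-[6-{[(3R)-5-acetyl-3-[(2E)-3,7-dimethylocta-2,6-dien-1-yl]-2,4-dihydroxy-3-methyl-6-oxocyclohexa-1,4-dien-1-yl]methyl}-5,7-dihydroxy-2,2-dimethyl-2H-chromen-8-yl]hexan-1-one | CCCCCC(=O)c1c(O)c(CC2=C(O)[C@@](C)(C/C=C(\C)CCC=C(C)C)C(O)=C(C(C)=O)C2=O)c(O)c2c1OC(C)(C)C=C2 | target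

**Totals**

Total step count: 10. Longest linear sequence: 8 steps (steps 3 to 10, from dimethyl methylmalonate).

**Steps most likely to fail**

Step 9. Three processes could defeat the annulation on the dimer. The primary diamine may be consumed by condensation with the acetyl trione of ring B (vinylogous amide formation), which would stall catalysis. The methylene bridge may scramble by retro-conjugate addition under warm amine-salt conditions. The silyl ether may be lost before ring closure, which would let O4 compete with O6. The fallback reverses the order of annulation and bridging, so that ring B never meets the amine catalyst. It sets out from 4, which has two equivalent free carbons and O4 blocked. Condensation of 4 with one equivalent of 18 under ethylenediammonium diacetate in toluene should pass through the transient monomeric ring-A dienone F1 and give 1-[5-(tert-butyldimethylsilyloxy)-7-hydroxy-2,2-dimethyl-2H-chromen-8-yl]hexan-1-one F2. F2 has one free aromatic carbon between its hydroxyl and its silyl ether; alkylation there by the Mannich salt 15 (NaOAc, MeCN, 60 °C, through 16) should rejoin the route at 20.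

Step 4. The esterase may discriminate poorly between the two enantiotopic ester groups, or in the opposite sense, and the lipophilic substrate may be turned over slowly. The fallback is a classical resolution that sets out from 7 and returns at 8. Half-saponification of 7 with one equivalent of KOH in methanol should give the racemic half-ester F3. The (R)-acid would then be separated by crystallisation of its diastereomeric 1-phenylethylammonium salt F4; the amine enantiomer that makes this diastereomer the less soluble would be chosen by trial. Acidification of F4 returns 8.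

Step 8. The arene may be alkylated a second time at its remaining free carbon, the methylidene trione may self-condense, the aryl silyl ether may be cleaved by acetate or amine, and attack next to the silyl ether may be slow. The fallback inverts the polarity of the bridge-forming event; it sets out from 4 and 13 and returns at 17. Aminomethylation of 4 with one equivalent of 14 should give the benzylic Mannich salt F5. Buffered warming of F5 with the acidic trione 13 (NaOAc, MeCN) should release the ortho-quinone methide F6, and conjugate addition of the enolised trione through C6, its only free carbon, gives 17.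

Further compounds
F1 | step 9 | ring-A dienone from 4 and 3-methylbut-2-enal, C5 carrying =CH–CH=C(CH3)2 and O6 as carbonyl (transient) | CCCCCC(=O)C1=C(O)C=C(O[Si](C)(C)C(C)(C)C)C(=CC=C(C)C)C1=O
F2 | step 9 | 1-[5-(tert-butyldimethylsilyloxy)-7-hydroxy-2,2-dimethyl-2H-chromen-8-yl]hexan-1-one | CCCCCC(=O)c1c(O)cc(O[Si](C)(C)C(C)(C)C)c2c1OC(C)(C)C=C2
F3 | step 4 | racemic 2-[(2E)-3,7-dimethylocta-2,6-dien-1-yl]-3-methoxy-2-methyl-3-oxopropanoic acid | COC(=O)C(C)(C/C=C(\C)CCC=C(C)C)C(O)=O
F4 | step 4 | 1-phenylethylammonium (2R)-2-[(2E)-3,7-dimethylocta-2,6-dien-1-yl]-3-methoxy-2-methyl-3-oxopropanoate (the SMILES omits the configuration of the amine) | COC(=O)[C@](C)(C/C=C(\C)CCC=C(C)C)C(=O)[O-].CC([NH3+])c1ccccc1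
F5 | step 8 | 1-{4-(tert-butyldimethylsilyloxy)-3-[(dimethylammonio)methyl]-2,6-dihydroxyphenyl}hexan-1-one iodide | CCCCCC(=O)c1c(O)c(C[NH+](C)C)c(O[Si](C)(C)C(C)(C)C)cc1O.[I-]
F6 | step 8 | ortho-quinone methide of ring A, C3 carrying =CH2 and O2 as carbonyl (transient) | CCCCCC(=O)C1=C(O)C=C(O[Si](C)(C)C(C)(C)C)C(=C)C1=O
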